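Over 15 h at constant temperature, substrate takes up a gas that must first dissolve.

    dissolved gas → decomposed reagent (k1 = 0.0307 min⁻¹)
    dissolved gas + target → over-reaction product (k2 = 0.101 M⁻¹ min⁻¹)
    gas phase ⇌ dissolved gas, rate k3*(csat - [dissolved gas]) (k3 = 0.0238 min⁻¹, csat = 6.0 mM)
    substrate + dissolved gas → target (k4 = 0.154 M⁻¹ min⁻¹)
    2 substrate → homo dimer (k5 = 5.53 × 10⁻⁵ M⁻¹ min⁻¹)

substrate 0.050 M; gas phase 6.0 mM (held); time 15 h

- in percentages every species weighs as the substrate in it: one homo dimer counts as two
- two of one species on the left: rate k times its square, two consumed each time
- at the start none of the gas is dissolved
- run time (flask): 15 h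

* amount of target at 15 h, in percent of the substrate charged
* concentration of dissolved gas in solution at 15 h, in percent of saturation

I carry one quantity, the standing fraction of saturation: the transfer coefficient over itself plus the drains on the dissolved gas, 38.3% with substrate as charged. The dissolved gas adjusts within 16.1 min, far shorter than 15 h, and decomposition drains it faster than substrate does, so I hold the fraction constant. Substrate then decays pseudo-first-order, with exponent 0.318 at 15 h, and target is used up with 0.656 of substrate's rate constant. I drop the homo dimer, because the first half-life of substrate by that step alone, 3010 h, is far longer than the run. So I expect target at 24.5%.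

The forecast gives 24.2% and 38.8%, the level being “set mainly by the balance between gas transfer and decomposition”; its target is lower than mine and its fraction higher.

The flask gives 24.2% and 38.8%, as forecast.

In this flask the dissolved gas stood at 0.00229 M at 1.50 h and 0.00233 M at 15.0 h, while substrate fell to 72.7% and target passed 13.5% at 7.50 h. With the readings at 15.0 h put into its drains, the standing fraction of this flask becomes 38.8%. Carried to the same flask read at 2.5 d, my constant fraction gives substrate 28.0% and target 44.7%. That flask holds substrate 26.8%, target 44.4% and over-reaction product 28.1%.

(Its constants were set for the occasion; the rest is arithmetic.)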